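In ring A the three oxygens O1 (on C8a), O5 and O7 occupy the two ortho positions and the para position relative to C4a, the carbon that carries the C4 carbonyl. Each of these C–O bonds is therefore traced back to a C–F bond of a 2,4,6-trifluorobenzoyl group. In one flask the enolate oxygen of an open 1,3-diketone closes ring C on an ortho fluoride, and allyloxide then replaces the fluorides at C7 and C5. The precursor is a 2-allyloxy-1,3-diketone flanked by the trifluorophenyl ring and by ring B bearing 3'-O-allyl and 4'-O-benzyl groups. Global deallylation, sulfation that spares the chelated 5-OH, and hydrogenolysis complete the synthesis.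

Key step: step 5

Assumption: the sulfate esters 19 and 20 are drawn as hydrogen sulfates, like the target. At the bench they would be kept as triethylammonium or potassium salts near pH 7, because the free acids hydrolyse themselves, and the acid form is released when needed on a cold strong-acid cation-exchange resin.

Design points:
- One alkoxide serves both C5 and C7, so the key step needs no C5/C7 regiocontrol. O5 is told apart later by its hydrogen bond to the C4 carbonyl.
- The O3 allyl group sits on an enolisable carbon. Its enolates are therefore kept either cold with lithium as counterion or under a weak carbonate base, which keeps sigmatropic shifts out.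
- Ring B is metalated by bromine–lithium exchange at −78 °C, which is gentler on the allyl ether than magnesium insertion at reflux.
- The alkoxide is made beforehand in THF and the key step is run in NMP. NaH then never meets an amide solvent, and no dimethylamine can be transferred to ring A.
- The target has no stereocentre. The only one on the way, C2 of 12, is racemic and is erased on ring closure.

Step 1
Reactants: 1 2-(benzyloxy)-5-bromophenol; 2 allyl bromide
Product: 3 2-(allyloxy)-1-(benzyloxy)-4-bromobenzene
Conditions: allyl bromide, K2CO3, DMF, rt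
Reagents that add atoms: allyl bromide (2), C=CCBr
Why: Williamson ether synthesis, in which the phenoxide of 1 is alkylated by the allylic bromide in an SN2 reaction while the aryl bromide and the benzyl ether ignore K2CO3.

Step 2
Reactants: 4 allyloxyacetic acid; 5 N,O-dimethylhydroxylamine hydrochloride
Product: 7 2-(allyloxy)-N-methoxy-N-methylacetamide, via acyl imidazole 6 (not isolated)
Conditions: CDI, CH2Cl2, 0 °C to rt; then MeNH(OMe)·HCl, rt
Reagents that add atoms: N,O-dimethylhydroxylamine hydrochloride (5), CNOC.Cl
Why: Amide coupling through the acyl imidazole 6 is a standard entry to Weinreb amides, and it leaves the allyl ether untouched.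

Step 3
Reactants: 3 2-(allyloxy)-1-(benzyloxy)-4-bromobenzene; 7 2-(allyloxy)-N-methoxy-N-methylacetamide
Product: 9 2-(allyloxy)-1-[3-(allyloxy)-4-(benzyloxy)phenyl]ethan-1-one, via aryllithium 8 (not isolated)
Conditions: n-BuLi, THF, −78 °C; then 7, −78 to 0 °C; 1 M HCl quench
Reagents that add atoms: none
Why: Bromine–lithium exchange at −78 °C outruns any attack on the allyl or benzyl ether, and the Weinreb ketone synthesis stops cleanly after a single addition.

Step 4
Reactants: 9 2-(allyloxy)-1-[3-(allyloxy)-4-(benzyloxy)phenyl]ethan-1-one; 10 2,4,6-trifluorobenzoyl chloride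
Product: 12 2-(allyloxy)-1-[3-(allyloxy)-4-(benzyloxy)phenyl]-3-(2,4,6-trifluorophenyl)propane-1,3-dione, via lithium enolate 11 (not isolated)
Conditions: LiN(SiMe3)2 (2.2 equiv), THF, −78 °C; then 10, −78 °C; AcOH quench at −78 °C
Reagents that add atoms: 2,4,6-trifluorobenzoyl chloride (10), O=C(Cl)c1c(F)cc(F)cc1F
Why: Claisen-type C-acylation of a lithium enolate by an aroyl chloride, in which the chelated enolate 11 is made and consumed at −78 °C where α-allyloxy lithium enolates do not undergo [2,3]- or [3,3]-shifts, the second equivalent of base stores 12 as its diketonate, the cold acid quench forestalls early ring closure, and the new centre C2 is racemic, labile and erased in step 5.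

Step 5
Reactants: 12 2-(allyloxy)-1-[3-(allyloxy)-4-(benzyloxy)phenyl]-3-(2,4,6-trifluorophenyl)propane-1,3-dione; 13 allyl alcohol
Product: 17 3,5,7-tris(allyloxy)-2-[3-(allyloxy)-4-(benzyloxy)phenyl]-4H-chromen-4-one, via potassium enolate 14 (not isolated), via 5,7-difluoroflavone 15 (not isolated), via 5-fluoro-7-allyloxyflavone 16 (not isolated)
Conditions: dry K2CO3 (2 equiv), NMP, 25–40 °C until 12 is consumed; then NaOCH2CH=CH2 (from 13, 6 equiv, and NaH, 4 equiv, in THF) added to the same flask, 0 to 60 °C
Reagents that add atoms: allyl alcohol (13), C=CCO, delivered as sodium allyloxide, [Na+].[O-]CC=C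
Why: K2CO3 turns 12 into the delocalised enolate 14, whose oxygen on the ring B side adds to one ortho C–F carbon of the trifluorobenzoyl ring and expels fluoride; this is the intramolecular SNAr (addition–elimination) by which 1-(2-fluorophenyl)-1,3-diketones are routinely converted into flavones. Ring C closes as a six-membered ring in a formally 6-endo-trig mode, the negative charge of the adduct being passed through C4a to the C4 carbonyl, while attack through the enolate carbon would need a four-membered ring and the two ortho fluorides are equivalent, so 15 is the only possible closure product. Sodium allyloxide then displaces fluoride at C7 (para to C4a) and at C5 (ortho to C4a, helped by Na+ bound to the C4 oxygen), the ordinary intermolecular SNAr of fluorochromones with alkoxides, and each oxygen already installed (O1, then O7) is meta to the C–F bond still to react, so it does not push electron density onto the carbon under attack. The selectivity that matters is one of timing: alkoxide is added only after 12 has been consumed, which excludes retro-Claisen cleavage of the open diketone, and the weak base and low temperature of the first stage keep the O3 allyl group of 14 from a [2,3]- or [3,3]-shift. Since a single alkoxide serves both positions, displacement at C7 before C5 is expected in the dipolar solvent but is not required. No stereocentre is created, and the labile centre C2 of 12 disappears on ring closure.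

Step 6
Reactants: 17 3,5,7-tris(allyloxy)-2-[3-(allyloxy)-4-(benzyloxy)phenyl]-4H-chromen-4-one
Product: 18 2-[4-(benzyloxy)-3-hydroxyphenyl]-3,5,7-trihydroxy-4H-chromen-4-one (4'-O-benzylquercetin)
Conditions: Pd(PPh3)4 (cat.), morpholine (excess), THF, rt, Ar; dilute HCl work-up
Reagents that add atoms: none
Why: Tsuji–Trost-type deallylation, in which zerovalent palladium ionises each allyl ether to a π-allyl complex and a phenoxide, the large excess of morpholine traps the allyl fragment before ring A can be C-allylated, and the benzyl ether is inert.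

Step 7
Reactants: 18 4'-O-benzylquercetin
Product: 19 4'-O-benzylquercetin 3,7,3'-tris(hydrogen sulfate)
Conditions: SO3·NMe3 (6 equiv), Et3N, DMF, 50 °C; reversed-phase or size-exclusion purification of the salt
Reagents that add atoms: sulfur trioxide–trimethylamine complex, C[N+](C)(C)S(=O)(=O)[O-]
Why: O-sulfation of phenols by an amine–SO3 complex, in which the 3-, 7- and 3'-hydroxyls react as ammonium phenoxides whereas the 5-OH is tied up in a six-membered hydrogen bond to the C4 carbonyl and characteristically stays free in flavonoids under such conditions.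

Step 8
Reactants: 19 4'-O-benzylquercetin 3,7,3'-tris(hydrogen sulfate)
Product: 20 quercetin 3,3',7-trissulfate
Conditions: H2 (1 atm), Pd/C, MeOH–H2O, rt, on the neutral salt
Reagents that add atoms: none
Why: Catalytic hydrogenolysis cleaves the benzylic C–O bond and should leave the aryl sulfate esters and the tetrasubstituted C2=C3 bond of the flavonol untouched.

Compound list
1 | 2-(benzyloxy)-5-bromophenol | Oc1cc(Br)ccc1OCc1ccccc1 | starting material
2 | allyl bromide | C=CCBr | starting material
3 | 2-(allyloxy)-1-(benzyloxy)-4-bromobenzene | C=CCOc1cc(Br)ccc1OCc1ccccc1 | intermediate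
4 | allyloxyacetic acid | C=CCOCC(=O)O | starting material
5 | N,O-dimethylhydroxylamine hydrochloride | CNOC.Cl | starting material
6 | 2-(allyloxy)-1-(1H-imidazol-1-yl)ethan-1-one (acyl imidazole; not isolated) | C=CCOCC(=O)n1ccnc1 | intermediate
7 | 2-(allyloxy)-N-methoxy-N-methylacetamide | C=CCOCC(=O)N(C)OC | intermediate
8 | [3-(allyloxy)-4-(benzyloxy)phenyl]lithium (not isolated) | [Li]c1ccc(OCc2ccccc2)c(OCC=C)c1 | intermediate
9 | 2-(allyloxy)-1-[3-(allyloxy)-4-(benzyloxy)phenyl]ethan-1-one | C=CCOCC(=O)c1ccc(OCc2ccccc2)c(OCC=C)c1 | intermediate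
10 | 2,4,6-trifluorobenzoyl chloride | O=C(Cl)c1c(F)cc(F)cc1F | starting material
11 | lithium (Z)-enolate of 9, chelated through the allyloxy oxygen (not isolated) | [Li]O/C(=C\OCC=C)c1ccc(OCc2ccccc2)c(OCC=C)c1 | intermediate
12 | 2-(allyloxy)-1-[3-(allyloxy)-4-(benzyloxy)phenyl]-3-(2,4,6-trifluorophenyl)propane-1,3-dione (racemic and labile at C2) | C=CCOC(C(=O)c1ccc(OCc2ccccc2)c(OCC=C)c1)C(=O)c1c(F)cc(F)cc1F | intermediate
13 | allyl alcohol | C=CCO | starting material
14 | potassium enolate of 12, delocalised (not isolated) | [K+].[O-]C(=C(OCC=C)C(=O)c1c(F)cc(F)cc1F)c1ccc(OCc2ccccc2)c(OCC=C)c1 | intermediate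
15 | 3-(allyloxy)-2-[3-(allyloxy)-4-(benzyloxy)phenyl]-5,7-difluoro-4H-chromen-4-one (not isolated) | O=c1c(OCC=C)c(-c2ccc(OCc3ccccc3)c(OCC=C)c2)oc2cc(F)cc(F)c12 | intermediate
16 | 3,7-bis(allyloxy)-2-[3-(allyloxy)-4-(benzyloxy)phenyl]-5-fluoro-4H-chromen-4-one (not isolated) | O=c1c(OCC=C)c(-c2ccc(OCc3ccccc3)c(OCC=C)c2)oc2cc(OCC=C)cc(F)c12 | intermediate
17 | 3,5,7-tris(allyloxy)-2-[3-(allyloxy)-4-(benzyloxy)phenyl]-4H-chromen-4-one | O=c1c(OCC=C)c(-c2ccc(OCc3ccccc3)c(OCC=C)c2)oc2cc(OCC=C)cc(OCC=C)c12 | intermediate
18 | 2-[4-(benzyloxy)-3-hydroxyphenyl]-3,5,7-trihydroxy-4H-chromen-4-one (4'-O-benzylquercetin) | O=c1c(O)c(-c2ccc(OCc3ccccc3)c(O)c2)oc2cc(O)cc(O)c12 | intermediate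
19 | 4'-O-benzylquercetin 3,7,3'-tris(hydrogen sulfate) | O=c1c(OS(=O)(=O)O)c(-c2ccc(OCc3ccccc3)c(OS(=O)(=O)O)c2)oc2cc(OS(=O)(=O)O)cc(O)c12 | intermediate
20 | quercetin 3,3',7-trissulfate | O=c1c(OS(=O)(=O)O)c(-c2ccc(O)c(OS(=O)(=O)O)c2)oc2cc(OS(=O)(=O)O)cc(O)c12 | target

Total step count: 8. Longest linear sequence: 7 (steps 1, 3, 4, 5, 6, 7, 8; the branch through step 2 is equally long).

Steps most likely to fail

Step 5.
- What may go wrong: the second intermolecular displacement may stall as ring A grows richer in electrons. Allyloxide may add to C2 and open the pyranone ring. Allyl groups may drift to propenyl ethers on long heating in base. The diketone may be cleaved if alkoxide is added too early.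
- Fallback, from 9 back to 17: the ring A oxygens are bought instead of made. 5-Fluororesorcinol (Oc1cc(O)cc(F)c1) is allylated twice with 2 and K2CO3 to 1,3-bis(allyloxy)-5-fluorobenzene F1. Vilsmeier–Haack formylation (POCl3, DMF) para to one allyloxy group and next to fluorine gives 2,4-bis(allyloxy)-6-fluorobenzaldehyde F2. Aldol addition of enolate 11 (from 9 and LiN(SiMe3)2 at −78 °C) gives 2-(allyloxy)-1-[3-(allyloxy)-4-(benzyloxy)phenyl]-3-[2,4-bis(allyloxy)-6-fluorophenyl]-3-hydroxypropan-1-one F3 as a mixture of stereoisomers. Dess–Martin oxidation then gives 2-(allyloxy)-1-[3-(allyloxy)-4-(benzyloxy)phenyl]-3-[2,4-bis(allyloxy)-6-fluorophenyl]propane-1,3-dione F4. K2CO3 in NMP at about 80 °C closes ring C by the same intramolecular fluoride displacement and should deliver 17 with no alkoxide present at any point.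

Step 4.
- What may go wrong: O-acylation may compete with C-acylation at the hindered α-alkoxy enolate carbon, a second acylation may follow, or ring closure may start before the quench.
- Fallback, from 9 back to 12: the C–C bond is made by an aldol addition, which has no O/C ambiguity. Enolate 11 is added at −78 °C to 2,4,6-trifluorobenzaldehyde (O=Cc1c(F)cc(F)cc1F) to give 2-(allyloxy)-1-[3-(allyloxy)-4-(benzyloxy)phenyl]-3-hydroxy-3-(2,4,6-trifluorophenyl)propan-1-one F5 as a mixture of stereoisomers of no consequence. Dess–Martin oxidation in buffered CH2Cl2 then raises the carbinol to the ketone of 12.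

Step 7.
- What may go wrong: sulfation may be incomplete at the hindered O3', it may creep on to O5 under forcing, and the resulting mixtures of polyanions are hard to separate.
- Fallback, from 18 back to 19: the sulfates are introduced in masked, neutral form. 2,2,2-Trichloroethyl chlorosulfate (ClS(=O)(=O)OCC(Cl)(Cl)Cl) with Et3N and DMAP in THF should give 4'-O-benzylquercetin 3,7,3'-tris(2,2,2-trichloroethyl sulfate) F6. This compound can be freed of under- and over-sulfated material on silica gel. Reductive fragmentation with Zn dust and HCO2NH4 in MeOH then unmasks the three sulfate monoesters without touching the benzyl ether and gives 19 as its ammonium salt.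

Further compounds
F1 | step 5 | 1,3-bis(allyloxy)-5-fluorobenzene | C=CCOc1cc(F)cc(OCC=C)c1
F2 | step 5 | 2,4-bis(allyloxy)-6-fluorobenzaldehyde | O=Cc1c(F)cc(OCC=C)cc1OCC=C
F3 | step 5 | 2-(allyloxy)-1-[3-(allyloxy)-4-(benzyloxy)phenyl]-3-[2,4-bis(allyloxy)-6-fluorophenyl]-3-hydroxypropan-1-one (mixture of stereoisomers) | C=CCOC(C(O)c1c(F)cc(OCC=C)cc1OCC=C)C(=O)c1ccc(OCc2ccccc2)c(OCC=C)c1
F4 | step 5 | 2-(allyloxy)-1-[3-(allyloxy)-4-(benzyloxy)phenyl]-3-[2,4-bis(allyloxy)-6-fluorophenyl]propane-1,3-dione (racemic) | C=CCOC(C(=O)c1c(F)cc(OCC=C)cc1OCC=C)C(=O)c1ccc(OCc2ccccc2)c(OCC=C)c1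
F5 | step 4 | 2-(allyloxy)-1-[3-(allyloxy)-4-(benzyloxy)phenyl]-3-hydroxy-3-(2,4,6-trifluorophenyl)propan-1-one (mixture of stereoisomers) | C=CCOC(C(O)c1c(F)cc(F)cc1F)C(=O)c1ccc(OCc2ccccc2)c(OCC=C)c1
F6 | step 7 | 4'-O-benzylquercetin 3,7,3'-tris(2,2,2-trichloroethyl sulfate) | O=c1c(OS(=O)(=O)OCC(Cl)(Cl)Cl)c(-c2ccc(OCc3ccccc3)c(OS(=O)(=O)OCC(Cl)(Cl)Cl)c2)oc2cc(OS(=O)(=O)OCC(Cl)(Cl)Cl)cc(O)c12
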